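**Plan**

- Retrosynthesis: the C11–O aryl ether is cut first (isofraxidin), then the C3 ester, then C9–C11 (one-carbon homologation of a C9 ketone), and last the two ring A bonds C4–C5 and C1–C10.
- Enabling feature: ring B (C5–C10), with oxygen on C6, a functionalised carbon at C9 and methyl groups on C8 and C10, has the substitution pattern of 2,6-dimethyl-1,4-benzoquinone; C1–C4, with the C3 oxygen and the gem-dimethyl C4, is a 3-silyloxy-4-methylpenta-1,3-diene.
- Forward: the diene is made from isobutyraldehyde; a catalytic asymmetric Diels–Alder reaction closes ring A onto the quinone, which becomes ring B; C11 is added by methylenation and hydroboration at C9; isofraxidin is attached last.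
- Stereochemistry: C10 from the chiral titanium catalyst (quinone face); C5 by base equilibration to the trans-decalin; C3 by equatorial hydride delivery (axial 3α-oxygen); C9 by thermodynamic equilibration at the γ-position of the 7-en-6-one.

Key step: step 4

Numbering: drimane numbering is used (ring A = C1–C5 and C10; ring B = C5–C10; C11 on C9); β is the face of the C10 methyl group, α the opposite face.

Assumption: (R)-BINOL is taken as the ligand antipode that opens the quinone face leading to 7; should the sense of induction be opposite, (S)-BINOL is used with no other change.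

**Route**

Step 1
Reactants: 1 isobutyraldehyde; 2 vinylmagnesium bromide
Product: 3 4-methylpent-1-en-3-ol (racemic)
Conditions: THF, 0 °C; aq. NH4Cl
Reagents that add atoms: none
Why: Grignard 1,2-addition of a vinyl nucleophile to an unhindered aliphatic aldehyde is reliable, and the racemic carbinol centre is removed in step 2.

Step 2
Reactants: 3 4-methylpent-1-en-3-ol
Product: 4 4-methylpent-1-en-3-one
Conditions: Dess–Martin periodinane, CH2Cl2, 0 °C to rt
Reagents that add atoms: none
Why: Dess–Martin oxidation of a secondary allylic alcohol runs under neutral, non-nucleophilic conditions that should leave the polymerisable vinyl ketone intact.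

Step 3
Reactants: 4 4-methylpent-1-en-3-one
Product: 5 3-(tert-butyldimethylsilyloxy)-4-methylpenta-1,3-diene
Conditions: TBSOTf, Et3N, Et2O, 0 °C
Reagents that add atoms: tert-butyldimethylsilyl trifluoromethanesulfonate, CC(C)(C)[Si](C)(C)OS(=O)(=O)C(F)(F)F
Why: Soft enolisation with a silyl triflate and an amine base can only occur at the isopropyl methine, so the fully substituted enol silane (the 2-silyloxy-1,3-diene) should form as one regioisomer with no alkene geometry to control.

Step 4
Reactants: 5 3-(tert-butyldimethylsilyloxy)-4-methylpenta-1,3-diene; 6 2,6-dimethyl-1,4-benzoquinone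
Product: 7 cis-fused 3-(tert-butyldimethylsilyloxy)-11-nordrima-2,7-diene-6,9-dione (5β-H; 10β-CH3)
Conditions: (R)-BINOL-TiCl2 (10 mol %; from (R)-BINOL and TiCl2(Oi-Pr)2), 4 Å MS, CH2Cl2, −30 to 0 °C
Reagents that add atoms: none
Why: Proposed new method: a BINOL-titanium-catalysed quinone Diels–Alder reaction in which the 2-silyloxydiene carries a fully substituted enol-silane terminus with an inward methyl group, the closest known reactions being BINOL-titanium-catalysed cycloadditions of 2-silyloxydienes to quinones and Lewis-acid-promoted cycloadditions of hindered 2-silyloxydienes to α-methyl enones. Titanium coordinated to the less hindered quinone carbonyl (the future C6=O) lowers the LUMO, the enol-silane carbon C4 bonds to the unsubstituted quinone carbon C5 and the CH2 terminus C1 to the methyl-bearing C10, in an asynchronous concerted transition state or, at the stepwise limit, by Mukaiyama–Michael addition followed by Michael closure of the titanium enolate onto the silyloxyallyl cation. Ring A closes in a suprafacial [4+2] mode (at the stepwise limit a 6-endo-trig attack of the enolate carbon C10 on C1), which gives the cis ring fusion. C10 is set by the quinone face that the BINOL ligand leaves open, and C5 follows from suprafacial addition and is corrected in step 5. The step needs regiocontrol and face control but no endo/exo control, since neither diene terminus becomes a stereocentre and the two quinone alkenes are equivalent by symmetry. Regiochemistry rests on the substrates: the reverse orientation would have to join the two fully substituted carbons C4 and C10, which is expected to outweigh the electronic preference of a carbonyl-bound Lewis acid for attack at C10, and the trisubstituted ene-dione alkene left in 7 should not add a second diene.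

Step 5
Reactants: 7 cis-fused 3-(tert-butyldimethylsilyloxy)-11-nordrima-2,7-diene-6,9-dione
Product: 8 trans-fused 3-(tert-butyldimethylsilyloxy)-11-nordrima-2,7-diene-6,9-dione (5α-H; 10β-CH3)
Conditions: DBU (0.2 equiv), toluene, rt
Reagents that add atoms: none
Why: Amine-catalysed enolisation of the C6 ketone toward C5 equilibrates the ring fusion, and thermodynamic control should favour the trans-decalin with the quaternary C4 equatorial on ring B, which sets C5 (5α-H) relative to the fixed C10.

Step 6
Reactants: 8 trans-fused 3-(tert-butyldimethylsilyloxy)-11-nordrima-2,7-diene-6,9-dione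
Product: 9 6β-hydroxy-3-(tert-butyldimethylsilyloxy)-11-nordrima-2,7-dien-9-one
Conditions: NaBH4, CeCl3·7H2O, MeOH/CH2Cl2, −78 °C
Reagents that add atoms: none
Why: Luche 1,2-reduction should attack the C6 carbonyl (flanked by the C5 methine and a vinylic CH) in preference to the C9 carbonyl (next to the quaternary C10 and the methyl-bearing C8), with hydride arriving on the α face anti to the syn-axial C4β and C10 methyl groups; the 6β-alcohol is a temporary stereocentre that only masks C6.

Step 7
Reactants: 9 6β-hydroxy-3-(tert-butyldimethylsilyloxy)-11-nordrima-2,7-dien-9-one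
Product: 10 3-(tert-butyldimethylsilyloxy)drima-2,7,9(11)-trien-6β-ol
Conditions: Ph3PCH3Br, KN(SiMe3)2 (excess ylide), THF/toluene, 0 to 70 °C
Reagents that add atoms: methyltriphenylphosphonium bromide, C[P+](c1ccccc1)(c1ccccc1)c1ccccc1.[Br-]
Why: Wittig methylenation should convert the hindered C9 carbonyl into the exocyclic 9(11)-alkene on warming, because this ketone has no α-hydrogen to enolise, the C6 hydroxyl is carried as its potassium alkoxide and the silyl enol ether keeps the C3 carbonyl masked.

Step 8
Reactants: 10 3-(tert-butyldimethylsilyloxy)drima-2,7,9(11)-trien-6β-ol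
Product: 11 6β-hydroxydrima-7,9(11)-dien-3-one
Conditions: Bu4NF, AcOH, THF, 0 °C
Reagents that add atoms: none
Why: Fluoride cleavage of the silyl enol ether with C-protonation by the acetic acid buffer unmasks the C3 ketone under conditions too mild to ionise the dienylic alcohol.

Step 9
Reactants: 11 6β-hydroxydrima-7,9(11)-dien-3-one
Product: 12 drima-7,9(11)-diene-3α,6β-diol
Conditions: LiBH(s-Bu)3 (L-Selectride), THF, −78 °C; NaOH, H2O2
Reagents that add atoms: none
Why: Bulky trialkylborohydride reduction of a cyclohexanone next to a quaternary carbon proceeds by equatorial attack, so the axial 3α-alcohol is expected and C3 is set by substrate control, as is usual for 4,4-dimethyl-3-ketones of trans-decalins.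

Step 10
Reactants: 12 drima-7,9(11)-diene-3α,6β-diol
Product: 13 6β-hydroxydrima-7,9(11)-dien-3α-yl 3-methylbutanoate
Conditions: 3-methylbutanoyl chloride, pyridine, DMAP, CH2Cl2, 0 °C to rt
Reagents that add atoms: 3-methylbutanoyl chloride (isovaleryl chloride), CC(C)CC(=O)Cl
Why: DMAP-catalysed acylation should distinguish the two secondary alcohols, because the pseudoaxial 6β-hydroxyl is flanked by the syn-axial C4β and C10 methyl groups and only the 3α-hydroxyl is accessible.

Step 11
Reactants: 13 6β-hydroxydrima-7,9(11)-dien-3α-yl 3-methylbutanoate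
Product: 15 6β,11-dihydroxydrim-7-en-3α-yl 3-methylbutanoate (9α-H), via the C11 alkyl-9-BBN borane 14 (not isolated)
Conditions: 9-BBN, THF, 0 °C to rt; NaBO3·4H2O, H2O, rt
Reagents that add atoms: 9-BBN (9-borabicyclo[3.3.1]nonane), B1C2CCCC1CCC2 (boron in 14); sodium perborate NaBO3·4H2O, [Na+].[Na+].O[B-]1(O)OO[B-](O)(O)OO1 (oxygen at C11 in 15)
Why: Hydroboration–oxidation with a bulky dialkylborane places boron on the terminal CH2 of the exocyclic alkene (anti-Markovnikov) and leaves the trisubstituted ring alkene and the ester alone; hydrogen is expected to add to C9 from the α face, anti to the C10 methyl, but this C9 configuration is not relied upon because C9 is equilibrated in step 13.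

Step 12
Reactants: 15 6β,11-dihydroxydrim-7-en-3α-yl 3-methylbutanoate (9α-H)
Product: 16 11-hydroxy-6-oxodrim-7-en-3α-yl 3-methylbutanoate (9α-H; CH2OH β)
Conditions: MnO2 (excess), CH2Cl2, rt
Reagents that add atoms: none
Why: MnO2 oxidises allylic alcohols selectively, so the 6β-hydroxyl should become the enone carbonyl while the saturated primary C11 hydroxyl is untouched.

Step 13
Reactants: 16 11-hydroxy-6-oxodrim-7-en-3α-yl 3-methylbutanoate (9α-H; CH2OH β)
Product: 17 11-hydroxy-6-oxo-9-epi-drim-7-en-3α-yl 3-methylbutanoate (9β-H; CH2OH α)
Conditions: DBU, toluene, 80 °C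
Reagents that add atoms: none
Why: Vinylogous enolisation (γ-deprotonation to the linear dienolate and reprotonation at C9) epimerises the γ-stereocentre, and thermodynamic control should favour the pseudoaxial 9α-hydroxymethyl group because it escapes the A(1,2) strain with the C8 methyl group and the gauche contact with the C10 methyl group; C5, also enolisable, stays in its stable trans configuration and any remaining 16 is recycled.

Step 14
Reactants: 17 11-hydroxy-6-oxo-9-epi-drim-7-en-3α-yl 3-methylbutanoate; 18 isofraxidin (7-hydroxy-6,8-dimethoxy-2H-chromen-2-one)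
Product: 19 target: (3R,5R,9R,10R)-11-[(6,8-dimethoxy-2-oxo-2H-chromen-7-yl)oxy]-6-oxo-9-epi-drim-7-en-3α-yl 3-methylbutanoate
Conditions: PPh3, DIAD, THF, 0 °C to rt
Reagents that add atoms: none
Why: Mitsunobu etherification of the only free hydroxyl (primary, no stereocentre involved) with the acidic 7-hydroxycoumarin forms the C11–O–aryl bond under near-neutral conditions, and the 9β-hydrogen lies close to the enone plane, which should disfavour γ-deprotonation and hence elimination.

**Compound list**

1 | isobutyraldehyde (2-methylpropanal) | CC(C)C=O | starting material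
2 | vinylmagnesium bromide | C=C[Mg]Br | starting material
3 | 4-methylpent-1-en-3-ol (racemic) | C=CC(O)C(C)C | intermediate
4 | 4-methylpent-1-en-3-one | C=CC(=O)C(C)C | intermediate
5 | 3-(tert-butyldimethylsilyloxy)-4-methylpenta-1,3-diene | C=CC(O[Si](C)(C)C(C)(C)C)=C(C)C | intermediate
6 | 2,6-dimethyl-1,4-benzoquinone | CC1=CC(=O)C=C(C)C1=O | starting material
7 | cis-fused 3-(tert-butyldimethylsilyloxy)-11-nordrima-2,7-diene-6,9-dione (5β-H, 10β-CH3) | O=C1C(C)=CC(=O)[C@@H]2C(C)(C)C(O[Si](C)(C)C(C)(C)C)=CC[C@]12C | intermediate
8 | trans-fused 3-(tert-butyldimethylsilyloxy)-11-nordrima-2,7-diene-6,9-dione (5α-H, 10β-CH3) | O=C1C(C)=CC(=O)[C@H]2C(C)(C)C(O[Si](C)(C)C(C)(C)C)=CC[C@]12C | intermediate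
9 | 6β-hydroxy-3-(tert-butyldimethylsilyloxy)-11-nordrima-2,7-dien-9-one | O=C1C(C)=C[C@@H](O)[C@H]2C(C)(C)C(O[Si](C)(C)C(C)(C)C)=CC[C@]12C | intermediate
10 | 3-(tert-butyldimethylsilyloxy)drima-2,7,9(11)-trien-6β-ol | C=C1C(C)=C[C@@H](O)[C@H]2C(C)(C)C(O[Si](C)(C)C(C)(C)C)=CC[C@]12C | intermediate
11 | 6β-hydroxydrima-7,9(11)-dien-3-one | C=C1C(C)=C[C@@H](O)[C@H]2C(C)(C)C(=O)CC[C@]12C | intermediate
12 | drima-7,9(11)-diene-3α,6β-diol | C=C1C(C)=C[C@@H](O)[C@H]2C(C)(C)[C@H](O)CC[C@]12C | intermediate
13 | 6β-hydroxydrima-7,9(11)-dien-3α-yl 3-methylbutanoate | C=C1C(C)=C[C@@H](O)[C@H]2C(C)(C)[C@H](OC(=O)CC(C)C)CC[C@]12C | intermediate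
14 | 11-(9-borabicyclo[3.3.1]nonan-9-yl)-6β-hydroxydrim-7-en-3α-yl 3-methylbutanoate (9α-H; not isolated) | C(B3C4CCCC3CCC4)[C@H]1C(C)=C[C@@H](O)[C@H]2C(C)(C)[C@H](OC(=O)CC(C)C)CC[C@]12C | intermediate
15 | 6β,11-dihydroxydrim-7-en-3α-yl 3-methylbutanoate (9α-H) | OC[C@H]1C(C)=C[C@@H](O)[C@H]2C(C)(C)[C@H](OC(=O)CC(C)C)CC[C@]12C | intermediate
16 | 11-hydroxy-6-oxodrim-7-en-3α-yl 3-methylbutanoate (9α-H, CH2OH β) | OC[C@H]1C(C)=CC(=O)[C@H]2C(C)(C)[C@H](OC(=O)CC(C)C)CC[C@]12C | intermediate
17 | 11-hydroxy-6-oxo-9-epi-drim-7-en-3α-yl 3-methylbutanoate (9β-H, CH2OH α) | OC[C@@H]1C(C)=CC(=O)[C@H]2C(C)(C)[C@H](OC(=O)CC(C)C)CC[C@]12C | intermediate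
18 | isofraxidin (7-hydroxy-6,8-dimethoxy-2H-chromen-2-one) | COc1cc2ccc(=O)oc2c(OC)c1O | starting material
19 | (3R,5R,9R,10R)-11-[(6,8-dimethoxy-2-oxo-2H-chromen-7-yl)oxy]-6-oxo-9-epi-drim-7-en-3α-yl 3-methylbutanoate (CNP0279705.1) | COc1cc2ccc(=O)oc2c(OC)c1OC[C@@H]1C(C)=CC(=O)[C@H]2C(C)(C)[C@H](OC(=O)CC(C)C)CC[C@]12C | target

**Count and risks**

Total step count: 14. Longest linear sequence: 14 steps (1 to 19); 6 and 18 are purchased and enter in steps 4 and 14.

Steps most likely to fail:

1. Step 4 (Proposed new method). The inward methyl group of the diene may slow the cycloaddition so much that desilylation of the diene by the Lewis acid, or Mukaiyama–Michael addition followed by tautomerisation of the mono-adduct to a hydroquinone, overtakes ring closure. Independently, facial discrimination by the titanium complex on a non-chelating quinone may be poor. Fallback (known chemistry): setting out again from 5 and 6, the cycloaddition is run without chiral control, thermally in toluene or promoted by the achiral Lewis acid mixture AlBr3/AlMe3 in CH2Cl2, a combination established for hindered 2-silyloxydienes. This gives the racemic cis adduct, that is 7 together with the mirror-image cis adduct F1. DBU epimerisation as in step 5 gives the racemic trans dione, that is 8 together with the mirror-image trans dione F2. The antipodes are separated by preparative HPLC on a chiral stationary phase (cellulose tris(3,5-dimethylphenylcarbamate)), and the route is rejoined at 8.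

2. Step 13. The dienolate may expel hydroxide (vinylogous β-elimination) or lose formaldehyde (vinylogous retro-aldol cleavage) faster than it is reprotonated at C9, or the equilibration may stall with little net change. Fallback: the elimination is made the route. Setting out from 13, MnO2 oxidation of the allylic 6β-hydroxyl gives the linear dienone 6-oxodrima-7,9(11)-dien-3α-yl 3-methylbutanoate F3. Conjugate 1,6-addition of 18 to the exocyclic CH2 (catalytic Cs2CO3, MeCN, rt) and protonation of the resulting dienolate then take place under equilibrating conditions. Phenoxide addition and C9 protonation are both reversible, so the ether should settle in the more stable 9α configuration. This leads directly to 19, where the route is rejoined with steps 11 to 14 bypassed.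

3. Step 14. The alkoxyphosphonium intermediate may undergo β-elimination toward the conjugated exocyclic dienone (loss of Ph3PO together with the C9 hydrogen), or substitution at the β-branched, axially held CH2 may not take place. Fallback: the ether is formed before the enone exists. Setting out from 15, a Mitsunobu reaction with 18 at the primary hydroxyl gives the 6β-hydroxy aryl ether F4; the 6β-hydroxyl is too hindered to compete and no acidic γ-hydrogen is present. Dess–Martin oxidation gives the 9-epimer of the target F5. C9 is then equilibrated with catalytic DBU in the presence of added 18, which returns any phenoxide lost by elimination through conjugate re-addition, and the route is rejoined at 19.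

Further compounds
F1 | step 4 | mirror-image cis adduct (enantiomer of 7) | O=C1C(C)=CC(=O)[C@H]2C(C)(C)C(O[Si](C)(C)C(C)(C)C)=CC[C@@]12C
F2 | step 4 | mirror-image trans dione (enantiomer of 8) | O=C1C(C)=CC(=O)[C@@H]2C(C)(C)C(O[Si](C)(C)C(C)(C)C)=CC[C@@]12C
F3 | step 13 | 6-oxodrima-7,9(11)-dien-3α-yl 3-methylbutanoate | C=C1C(C)=CC(=O)[C@H]2C(C)(C)[C@H](OC(=O)CC(C)C)CC[C@]12C
F4 | step 14 | 11-[(6,8-dimethoxy-2-oxo-2H-chromen-7-yl)oxy]-6β-hydroxydrim-7-en-3α-yl 3-methylbutanoate (9α-H) | COc1cc2ccc(=O)oc2c(OC)c1OC[C@H]1C(C)=C[C@@H](O)[C@H]2C(C)(C)[C@H](OC(=O)CC(C)C)CC[C@]12C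
F5 | step 14 | 9-epimer of 19 (9α-H, CH2OAr β) | COc1cc2ccc(=O)oc2c(OC)c1OC[C@H]1C(C)=CC(=O)[C@H]2C(C)(C)[C@H](OC(=O)CC(C)C)CC[C@]12C
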